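## Retrosynthetic overview

1. Locants: ring C1 (CH bearing the chain), C2 (C=CH2), C3 (CHBr), C4 (CH2), C5 (CHBr), C6 (CMe2); chain C7, C8, C9 (carbinol), C10=C11. The plan rests on the adjacent atoms C1 and C2 of the only ring, the carbocycle C1–C6. A CH carrying one carbon (C7) sits next to a carbon carrying =CH2, with CMe2 (C6) on the other side of C1. This is the imprint of an allenic ester added across 1,1-dimethylbutadiene.
2. C3–Br (cis to C7) comes from C3–OH (trans to C7) by SN2. That alcohol comes from allylic oxidation of the C2 methylene system while the C1 and C5 groups are both equatorial.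
3. The C9 carbinol and vinyl group come from a Sharpless epoxy alcohol, then an E-enoate, a methyl ketone, and finally the C7 aldehyde plus an acetonyl phosphonate.
4. C5–Br (trans to C7) comes from C5–OH (cis to C7) by SN2. That alcohol comes from a temporary γ-lactone bridge C7(=O)–O–C5, made by iodolactonisation of the C4=C5 alkene.
5. Ring order: the carbocycle forms first (bonds C1–C6 and C2–C3, asymmetric [4+2]). The lactone ring forms second and is opened again. The oxirane at C9/C10 forms last and is also opened.

Key step: step 1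

Assumption: the route is written for the enantiomer of the prolinol-derived oxazaborolidinium catalyst that gives (R)-3, the two antipodes being equally available.

## Route

Step 1
Reactants: 1 ethyl buta-2,3-dienoate; 2 4-methylpenta-1,3-diene
Product: 3 ethyl (1R)-2,2-dimethyl-6-methylidenecyclohex-3-ene-1-carboxylate
Conditions: α,α-diphenylprolinol-derived B-(o-tolyl)oxazaborolidine (24 mol %; enantiomer chosen for (R)-3), Tf2NH (20 mol %), 2 (4 equiv), CH2Cl2, −40 → −10 °C
Reagents that add atoms: none
Why: Proposed new method: oxazaborolidinium-catalysed enantioselective Diels–Alder reactions are established for acrylate esters with acyclic dienes, and achiral Lewis acids are known to add allenic esters through their conjugated C=C bond, but the chiral cation has not been shown with an allenoate and a 4,4-disubstituted diene. The boron cation binds the ester carbonyl of 1 and lowers the LUMO of the Cα=Cβ π bond, while the terminal π bond lies orthogonal to the carbonyl, is not activated and survives as the C2 methylene. A suprafacial but strongly asynchronous [4π+2π] addition follows in which the CH2 terminus of 2 bonds first to the central allene carbon (C3–C2) and the CMe2 terminus then closes on the α-carbon (C6–C1), which closes the six-membered ring C1–C6 in one cycloaddition and leaves the C4=C5 alkene. C1, the only new stereocentre, is fixed by the catalyst, whose aryl groups cover one face of the bound s-trans allenoate (held by the α-C–H···O contact accepted for acrylates), so that 2 adds to the open face, and endo/exo orientation is irrelevant because no second stereocentre forms. The step needs ortho regioselectivity, which the two methyl donors secure by placing the larger HOMO coefficient on the CH2 terminus and by stabilising developing positive charge at the CMe2 end. It also needs the diene to survive, so the oxazaborolidine is kept in slight excess over Tf2NH and no free acid can start cationic oligomerisation while the Z-methyl group slows entry into the s-cis form.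

Step 2
Reactants: 3 ethyl (1R)-2,2-dimethyl-6-methylidenecyclohex-3-ene-1-carboxylate
Product: 4 (1R,4R,5R)-4-iodo-8,8-dimethyl-2-methylidene-6-oxabicyclo[3.2.1]octan-7-one
Conditions: I2 (3 equiv), MeCN, 0 °C → rt, dark
Reagents that add atoms: iodine, II
Why: This is an iodolactonisation run directly on the ester, with iodide removing the ethyl group, chosen because C1–H is both allylic and α to the carbonyl and would not survive saponification of this hindered ester without racemisation or migration of the C2 methylene; iodonium formation is reversible at both alkenes, but only the C4=C5 iodonium on the face opposite the axial ester can be trapped 5-exo by the carbonyl oxygen at C5 (closure onto C2 would need a four-membered ring), so anti addition sets C5–O cis to C7 and C4–I trans to it.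

Step 3
Reactants: 4 (1R,4R,5R)-4-iodo-8,8-dimethyl-2-methylidene-6-oxabicyclo[3.2.1]octan-7-one
Product: 5 (1R,5S)-8,8-dimethyl-2-methylidene-6-oxabicyclo[3.2.1]octan-7-one
Conditions: Bu3SnH, AIBN (cat.), toluene, 80 °C
Reagents that add atoms: none
Why: In this radical-chain tin hydride dehalogenation of an iodolactone, the secondary C4 radical takes hydrogen faster than it can close reversibly onto the C2 methylene or lose the β-acyloxy group, so C1 and C5 are untouched and the C4 stereocentre simply disappears.

Step 4
Reactants: 5 (1R,5S)-8,8-dimethyl-2-methylidene-6-oxabicyclo[3.2.1]octan-7-one; 6 N,O-dimethylhydroxylamine hydrochloride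
Product: 7 (1R,3S)-3-hydroxy-N-methoxy-N,2,2-trimethyl-6-methylidenecyclohexane-1-carboxamide (C5–OH cis to C7)
Conditions: AlMe3, CH2Cl2, 0 °C → rt
Reagents that add atoms: none
Why: Weinreb aminolysis of the lactone with the aluminium amide is a non-basic acyl–oxygen cleavage that frees C5–OH with its configuration intact and keeps C7 one reduction away from the aldehyde, and it replaces a direct bromide attack on the C5–O bond of 5, since a carboxylate on a neopentyl secondary carbon would leave only under acid strong enough to move the C2 methylene into the ring.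

Step 5
Reactants: 7 (1R,3S)-3-hydroxy-N-methoxy-N,2,2-trimethyl-6-methylidenecyclohexane-1-carboxamide
Product: 8 (1S,3S,5S)-3,5-dihydroxy-N-methoxy-N,2,2-trimethyl-6-methylidenecyclohexane-1-carboxamide (new C3–OH trans to C7)
Conditions: SeO2 (0.3 equiv), t-BuOOH (3 equiv), CH2Cl2, 0 °C → rt
Reagents that add atoms: tert-butyl hydroperoxide, CC(C)(C)OO (terminal oxidant; the oxygen is relayed through selenium dioxide, O=[Se]=O)
Why: Selenium dioxide allylic oxidation (ene reaction, then [2,3]-sigmatropic shift) is placed before the C5 inversion on purpose: the tertiary, carbonyl-deactivated C1–H stays out so C3 reacts, and in the chair with the C1 and C5 groups both equatorial the axial C3–H on the face opposite C7 is removed and oxygen returns axially to that face past axial hydrogens only, whereas the other face would need a chair with three syn-axial groups, so C3–OH is set trans to C7.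

Step 6
Reactants: 8 (1S,3S,5S)-3,5-dihydroxy-N-methoxy-N,2,2-trimethyl-6-methylidenecyclohexane-1-carboxamide
Product: 9 (1S,3S,5S)-5-[(tert-butyldimethylsilyl)oxy]-3-hydroxy-N-methoxy-N,2,2-trimethyl-6-methylidenecyclohexane-1-carboxamide (route locants: OTBS at C3, OH at C5)
Conditions: TBSCl (1.1 equiv), imidazole, DMF, 0 °C
Reagents that add atoms: tert-butyldimethylsilyl chloride, CC(C)(C)[Si](C)(C)Cl
Why: In this kinetically selective silylation, the allylic C3 carbinol stands beside the flat sp2 carbon C2 and should react well ahead of the C5 carbinol, which is flanked by the quaternary C6 and gauche to both of its methyl groups.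

Step 7
Reactants: 9 (1S,3S,5S)-5-[(tert-butyldimethylsilyl)oxy]-3-hydroxy-N-methoxy-N,2,2-trimethyl-6-methylidenecyclohexane-1-carboxamide
Product: 10 (1R,3R,5S)-3-bromo-5-[(tert-butyldimethylsilyl)oxy]-N-methoxy-N,2,2-trimethyl-6-methylidenecyclohexane-1-carboxamide (route locants: Br at C5, trans to C7)
Conditions: CBr4, P(n-Oct)3, toluene, 0 → 70 °C
Reagents that add atoms: carbon tetrabromide, BrC(Br)(Br)Br
Why: This is an Appel bromination in the trialkylphosphine/hot toluene variant used for hindered secondary carbinols: bromide displaces the alkoxyphosphonium group by SN2 through the accessible ring-flipped chair in which the leaving group is axial, which inverts C5 and places bromine trans to C7, and the amide, being on the same face as the leaving group, cannot participate from the rear.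

Step 8
Reactants: 10 (1R,3R,5S)-3-bromo-5-[(tert-butyldimethylsilyl)oxy]-N-methoxy-N,2,2-trimethyl-6-methylidenecyclohexane-1-carboxamide
Product: 11 (1R,3R,5S)-3-bromo-5-[(tert-butyldimethylsilyl)oxy]-2,2-dimethyl-6-methylidenecyclohexane-1-carbaldehyde
Conditions: DIBAL-H, THF, −78 °C
Reagents that add atoms: none
Why: Hydride reduction of a Weinreb amide stops at the chelated tetrahedral intermediate and releases the aldehyde only on work-up, the alkyl bromide, silyl ether and alkene are inert at this temperature, and C1 never meets base.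

Step 9
Reactants: 11 (1R,3R,5S)-3-bromo-5-[(tert-butyldimethylsilyl)oxy]-2,2-dimethyl-6-methylidenecyclohexane-1-carbaldehyde; 12 diethyl (2-oxopropyl)phosphonate
Product: 13 (3E)-4-[(1R,3R,5S)-3-bromo-5-[(tert-butyldimethylsilyl)oxy]-2,2-dimethyl-6-methylidenecyclohexyl]but-3-en-2-one
Conditions: LiCl, i-Pr2NEt, MeCN, rt
Reagents that add atoms: none
Why: In this Horner–Wadsworth–Emmons olefination under Masamune–Roush conditions, the lithium-chelated β-ketophosphonate is deprotonated by an amine too weak to enolise the β,γ-unsaturated aldehyde at a competitive rate, so C1 is kept and the stabilised carbanion should give the E-enone (C7=C8).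

Step 10
Reactants: 13 (3E)-4-[(1R,3R,5S)-3-bromo-5-[(tert-butyldimethylsilyl)oxy]-2,2-dimethyl-6-methylidenecyclohexyl]but-3-en-2-one
Product: 14 4-[(1R,3R,5S)-3-bromo-5-[(tert-butyldimethylsilyl)oxy]-2,2-dimethyl-6-methylidenecyclohexyl]butan-2-one
Conditions: [(Ph3P)CuH]6 (Stryker reagent), toluene, H2O (proton source), rt
Reagents that add atoms: none
Why: Copper hydride conjugate reduction delivers hydride only to the electron-poor C7=C8 bond and leaves the unactivated C2 methylene, the secondary bromide and the silyl ether alone, which hydrogenation could not do.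

Step 11
Reactants: 14 4-[(1R,3R,5S)-3-bromo-5-[(tert-butyldimethylsilyl)oxy]-2,2-dimethyl-6-methylidenecyclohexyl]butan-2-one; 15 triethyl phosphonoacetate
Product: 16 ethyl (2E)-5-[(1R,3R,5S)-3-bromo-5-[(tert-butyldimethylsilyl)oxy]-2,2-dimethyl-6-methylidenecyclohexyl]-3-methylpent-2-enoate
Conditions: NaH, THF, 0 °C → rt
Reagents that add atoms: none
Why: In this Horner–Wadsworth–Emmons olefination of a methyl ketone, reversible addition favours the isomer with the ester anti to the larger C8 chain, so the E-enoate should prevail and the minor Z isomer is removed by chromatography here or after step 12.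

Step 12
Reactants: 16 ethyl (2E)-5-[(1R,3R,5S)-3-bromo-5-[(tert-butyldimethylsilyl)oxy]-2,2-dimethyl-6-methylidenecyclohexyl]-3-methylpent-2-enoate
Product: 17 (2E)-5-[(1R,3R,5S)-3-bromo-5-[(tert-butyldimethylsilyl)oxy]-2,2-dimethyl-6-methylidenecyclohexyl]-3-methylpent-2-en-1-ol
Conditions: DIBAL-H (2.5 equiv), CH2Cl2, −78 °C
Reagents that add atoms: none
Why: DIBAL-H reduces the enoate 1,2 to the allylic alcohol without touching the alkene geometry, the bromide or the silyl ether.

Step 13
Reactants: 17 (2E)-5-[(1R,3R,5S)-3-bromo-5-[(tert-butyldimethylsilyl)oxy]-2,2-dimethyl-6-methylidenecyclohexyl]-3-methylpent-2-en-1-ol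
Product: 18 [(2S,3S)-3-{2-[(1R,3R,5S)-3-bromo-5-[(tert-butyldimethylsilyl)oxy]-2,2-dimethyl-6-methylidenecyclohexyl]ethyl}-3-methyloxiran-2-yl]methanol
Conditions: Ti(Oi-Pr)4 (10 mol %), L-(+)-DET (12 mol %), t-BuOOH, 4 Å MS, CH2Cl2, −20 °C
Reagents that add atoms: tert-butyl hydroperoxide, CC(C)(C)OO
Why: Sharpless asymmetric epoxidation runs under pure reagent control because the ring stereocentres are remote; with L-(+)-tartrate an E-3-methylalk-2-en-1-ol of the geraniol type gives the (2S,3S)-epoxide, which fixes C9 as S, and the C2 methylene has no free allylic hydroxyl to bind titanium and is not oxidised.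

Step 14
Reactants: 18 [(2S,3S)-3-{2-[(1R,3R,5S)-3-bromo-5-[(tert-butyldimethylsilyl)oxy]-2,2-dimethyl-6-methylidenecyclohexyl]ethyl}-3-methyloxiran-2-yl]methanol
Product: 19 (2R,3S)-3-{2-[(1R,3R,5S)-3-bromo-5-[(tert-butyldimethylsilyl)oxy]-2,2-dimethyl-6-methylidenecyclohexyl]ethyl}-2-(iodomethyl)-3-methyloxirane
Conditions: PPh3, imidazole, I2, THF, 0 °C
Reagents that add atoms: iodine, II
Why: Appel-type iodination of the primary alcohol (Garegg–Samuelsson conditions) proceeds by SN2 at the unhindered C11 and leaves the oxirane and both of its stereocentres unchanged in space (the C10 descriptor changes only by priority).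

Step 15
Reactants: 19 (2R,3S)-3-{2-[(1R,3R,5S)-3-bromo-5-[(tert-butyldimethylsilyl)oxy]-2,2-dimethyl-6-methylidenecyclohexyl]ethyl}-2-(iodomethyl)-3-methyloxirane
Product: 20 (3S)-5-[(1R,3R,5S)-3-bromo-5-[(tert-butyldimethylsilyl)oxy]-2,2-dimethyl-6-methylidenecyclohexyl]-3-methylpent-1-en-3-ol
Conditions: Zn dust, EtOH, 60 °C
Reagents that add atoms: none
Why: In this reductive β-elimination of a 2,3-epoxy iodide, zinc inserts into the primary C–I bond and expels the C10–O bond to give the C10=C11 vinyl group, the C9–O bond is never broken so C9 stays S, and the unactivated secondary C5 bromide is inert to zinc dust, which is why the allylic C3 bromide is introduced only afterwards.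

Step 16
Reactants: 20 (3S)-5-[(1R,3R,5S)-3-bromo-5-[(tert-butyldimethylsilyl)oxy]-2,2-dimethyl-6-methylidenecyclohexyl]-3-methylpent-1-en-3-ol
Product: 21 (3S)-5-[(1R,3R,5S)-3-bromo-5-hydroxy-2,2-dimethyl-6-methylidenecyclohexyl]-3-methylpent-1-en-3-ol (route locants: OH at C3, Br at C5, both trans to C7)
Conditions: TBAF, AcOH (1:1), THF, rt
Reagents that add atoms: none
Why: Buffering the fluoride desilylation with acetic acid avoids E2 loss of HBr across C4–C5, and the freed C3 oxygen sits on the same face as the C5 bromine so it cannot displace it.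

Step 17
Reactants: 21 (3S)-5-[(1R,3R,5S)-3-bromo-5-hydroxy-2,2-dimethyl-6-methylidenecyclohexyl]-3-methylpent-1-en-3-ol
Product: 22 (3S)-5-[(1S,3R,5R)-3,5-dibromo-2,2-dimethyl-6-methylidenecyclohexyl]-3-methylpent-1-en-3-ol (target)
Conditions: CBr4 (1.2 equiv), PPh3 (1.3 equiv), CH2Cl2, −30 → 0 °C
Reagents that add atoms: carbon tetrabromide, BrC(Br)(Br)Br
Why: In this Appel bromination of the secondary allylic alcohol, the phosphonium salt forms at the accessible C3 hydroxyl rather than at the tertiary C9 carbinol, direct SN2 attack by bromide inverts C3 and places bromine cis to C7, and low temperature, a non-polar medium and near-stoichiometric reagent are chosen to hold back SN2′ transposition.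

## Compound list

1 | ethyl buta-2,3-dienoate | C=C=CC(=O)OCC | starting material
2 | 4-methylpenta-1,3-diene | C=CC=C(C)C | starting material
3 | ethyl (1R)-2,2-dimethyl-6-methylidenecyclohex-3-ene-1-carboxylate | CCOC(=O)[C@@H]1C(=C)CC=CC1(C)C | intermediate
4 | (1R,4R,5R)-4-iodo-8,8-dimethyl-2-methylidene-6-oxabicyclo[3.2.1]octan-7-one | O=C2[C@@H]1C(=C)C[C@@H](I)[C@H](O2)C1(C)C | intermediate
5 | (1R,5S)-8,8-dimethyl-2-methylidene-6-oxabicyclo[3.2.1]octan-7-one | O=C2[C@@H]1C(=C)CC[C@H](O2)C1(C)C | intermediate
6 | N,O-dimethylhydroxylamine hydrochloride | CNOC.Cl | starting material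
7 | (1R,3S)-3-hydroxy-N-methoxy-N,2,2-trimethyl-6-methylidenecyclohexane-1-carboxamide | CON(C)C(=O)[C@@H]1C(=C)CC[C@H](O)C1(C)C | intermediate
8 | (1S,3S,5S)-3,5-dihydroxy-N-methoxy-N,2,2-trimethyl-6-methylidenecyclohexane-1-carboxamide | CON(C)C(=O)[C@@H]1C(=C)[C@@H](O)C[C@H](O)C1(C)C | intermediate
9 | (1S,3S,5S)-5-[(tert-butyldimethylsilyl)oxy]-3-hydroxy-N-methoxy-N,2,2-trimethyl-6-methylidenecyclohexane-1-carboxamide | CON(C)C(=O)[C@@H]1C(=C)[C@@H](O[Si](C)(C)C(C)(C)C)C[C@H](O)C1(C)C | intermediate
10 | (1R,3R,5S)-3-bromo-5-[(tert-butyldimethylsilyl)oxy]-N-methoxy-N,2,2-trimethyl-6-methylidenecyclohexane-1-carboxamide | CON(C)C(=O)[C@@H]1C(=C)[C@@H](O[Si](C)(C)C(C)(C)C)C[C@@H](Br)C1(C)C | intermediate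
11 | (1R,3R,5S)-3-bromo-5-[(tert-butyldimethylsilyl)oxy]-2,2-dimethyl-6-methylidenecyclohexane-1-carbaldehyde | O=C[C@@H]1C(=C)[C@@H](O[Si](C)(C)C(C)(C)C)C[C@@H](Br)C1(C)C | intermediate
12 | diethyl (2-oxopropyl)phosphonate | CCOP(=O)(CC(C)=O)OCC | starting material
13 | (3E)-4-[(1R,3R,5S)-3-bromo-5-[(tert-butyldimethylsilyl)oxy]-2,2-dimethyl-6-methylidenecyclohexyl]but-3-en-2-one | CC(=O)/C=C/[C@@H]1C(=C)[C@@H](O[Si](C)(C)C(C)(C)C)C[C@@H](Br)C1(C)C | intermediate
14 | 4-[(1R,3R,5S)-3-bromo-5-[(tert-butyldimethylsilyl)oxy]-2,2-dimethyl-6-methylidenecyclohexyl]butan-2-one | CC(=O)CC[C@@H]1C(=C)[C@@H](O[Si](C)(C)C(C)(C)C)C[C@@H](Br)C1(C)C | intermediate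
15 | triethyl phosphonoacetate | CCOC(=O)CP(=O)(OCC)OCC | starting material
16 | ethyl (2E)-5-[(1R,3R,5S)-3-bromo-5-[(tert-butyldimethylsilyl)oxy]-2,2-dimethyl-6-methylidenecyclohexyl]-3-methylpent-2-enoate | CCOC(=O)/C=C(\C)CC[C@@H]1C(=C)[C@@H](O[Si](C)(C)C(C)(C)C)C[C@@H](Br)C1(C)C | intermediate
17 | (2E)-5-[(1R,3R,5S)-3-bromo-5-[(tert-butyldimethylsilyl)oxy]-2,2-dimethyl-6-methylidenecyclohexyl]-3-methylpent-2-en-1-ol | OC/C=C(\C)CC[C@@H]1C(=C)[C@@H](O[Si](C)(C)C(C)(C)C)C[C@@H](Br)C1(C)C | intermediate
18 | [(2S,3S)-3-{2-[(1R,3R,5S)-3-bromo-5-[(tert-butyldimethylsilyl)oxy]-2,2-dimethyl-6-methylidenecyclohexyl]ethyl}-3-methyloxiran-2-yl]methanol | OC[C@@H]1O[C@@]1(C)CC[C@@H]1C(=C)[C@@H](O[Si](C)(C)C(C)(C)C)C[C@@H](Br)C1(C)C | intermediate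
19 | (2R,3S)-3-{2-[(1R,3R,5S)-3-bromo-5-[(tert-butyldimethylsilyl)oxy]-2,2-dimethyl-6-methylidenecyclohexyl]ethyl}-2-(iodomethyl)-3-methyloxirane | IC[C@@H]1O[C@@]1(C)CC[C@@H]1C(=C)[C@@H](O[Si](C)(C)C(C)(C)C)C[C@@H](Br)C1(C)C | intermediate
20 | (3S)-5-[(1R,3R,5S)-3-bromo-5-[(tert-butyldimethylsilyl)oxy]-2,2-dimethyl-6-methylidenecyclohexyl]-3-methylpent-1-en-3-ol | C=C[C@@](C)(O)CC[C@@H]1C(=C)[C@@H](O[Si](C)(C)C(C)(C)C)C[C@@H](Br)C1(C)C | intermediate
21 | (3S)-5-[(1R,3R,5S)-3-bromo-5-hydroxy-2,2-dimethyl-6-methylidenecyclohexyl]-3-methylpent-1-en-3-ol | C=C[C@@](C)(O)CC[C@@H]1C(=C)[C@@H](O)C[C@@H](Br)C1(C)C | intermediate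
22 | (3S)-5-[(1S,3R,5R)-3,5-dibromo-2,2-dimethyl-6-methylidenecyclohexyl]-3-methylpent-1-en-3-ol | C=C[C@@](C)(O)CC[C@@H]1C(=C)[C@H](Br)C[C@@H](Br)C1(C)C | target

## Step count and risks

Total step count: 17. Longest linear sequence: 17 steps (from 1 and 2 to 22).

**Step 1 (labelled step).**
- What may go wrong: the Z-methyl group may keep the diene out of the s-cis form for so long that other processes win. These are acid-induced oligomerisation of the diene, stepwise collapse of the zwitterionic pathway to open-chain or four-membered products, or weak facial discrimination.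
- Fallback (known chemistry only; sets out from 1 and 2, returns at 4). The cycloaddition is run without asymmetric induction, with a stoichiometric achiral Lewis acid (EtAlCl2, CH2Cl2, −20 °C → rt), to give racemic ethyl 2,2-dimethyl-6-methylidenecyclohex-3-ene-1-carboxylate F1.
- LiAlH4 in Et2O reduces it to racemic (2,2-dimethyl-6-methylidenecyclohex-3-en-1-yl)methanol F2.
- TEMPO/PhI(OAc)2 in aqueous MeCN oxidises this to racemic 2,2-dimethyl-6-methylidenecyclohex-3-ene-1-carboxylic acid F3 without any basic step.
- Classical resolution by fractional crystallisation with (S)-1-phenylethylamine gives (S)-1-phenylethylammonium (1R)-2,2-dimethyl-6-methylidenecyclohex-3-ene-1-carboxylate F4. The antipodal amine is used if it gives the less soluble salt of the (R)-acid.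
- Dilute acid liberates (1R)-2,2-dimethyl-6-methylidenecyclohex-3-ene-1-carboxylic acid F5. Standard iodolactonisation of the free acid (I2, KI, NaHCO3, H2O/CH2Cl2) then gives 4.

**Step 7.**
- What may go wrong: backside attack at the neopentyl carbon C5 may be too slow. The activated oxygen would then be lost by elimination towards C4 or by migration of a C6 methyl group instead of substitution.
- Fallback (sets out from 9, returns at 10). Activation and displacement are separated.
- ClCH2SO2Cl and pyridine at 0 °C give the isolable (1S,3S,5S)-5-[(tert-butyldimethylsilyl)oxy]-3-[(chloromethanesulfonyl)oxy]-N-methoxy-N,2,2-trimethyl-6-methylidenecyclohexane-1-carboxamide F6. This sulfonate leaves far better than a mesylate yet can still be purified.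
- F6 is then treated with an excess of dry, unsolvated bromide (LiBr in DMF, or Bu4NBr in toluene) at the lowest temperature that gives conversion, which delivers 10 with inversion.

**Step 17.**
- What may go wrong: bromide may end up on the exocyclic carbon by SN2′ attack or by bromide-induced equilibration. Ionisation may erode the C3 configuration. The tertiary C9 carbinol may be activated in competition.
- Fallback (sets out from 21, returns at 22). The tertiary alcohol is masked and a discrete sulfonate is displaced in the cold.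
- Excess TMS-imidazole gives (3S)-5-[(1R,3R,5S)-3-bromo-2,2-dimethyl-6-methylidene-5-(trimethylsilyloxy)cyclohexyl]-3-methyl-3-(trimethylsilyloxy)pent-1-ene F7.
- K2CO3 in MeOH at 0 °C cleaves only the secondary silyl ether, to give (1S,3R,5R)-5-bromo-4,4-dimethyl-2-methylidene-3-[(3S)-3-methyl-3-(trimethylsilyloxy)pent-4-en-1-yl]cyclohexan-1-ol F8.
- MsCl/Et3N at −40 °C gives its C3 methanesulfonate F9, which is used at once.
- LiBr in THF at −40 → −10 °C gives the C9-O-trimethylsilyl ether of the target F10.
- Citric acid in MeOH at 0 °C removes the tertiary silyl ether to give 22.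

## Further compounds

F1 | step 1 | racemic ethyl 2,2-dimethyl-6-methylidenecyclohex-3-ene-1-carboxylate | CCOC(=O)C1C(=C)CC=CC1(C)C
F2 | step 1 | racemic (2,2-dimethyl-6-methylidenecyclohex-3-en-1-yl)methanol | OCC1C(=C)CC=CC1(C)C
F3 | step 1 | racemic 2,2-dimethyl-6-methylidenecyclohex-3-ene-1-carboxylic acid | OC(=O)C1C(=C)CC=CC1(C)C
F4 | step 1 | (S)-1-phenylethylammonium (1R)-2,2-dimethyl-6-methylidenecyclohex-3-ene-1-carboxylate | C[C@H]([NH3+])c1ccccc1.[O-]C(=O)[C@@H]1C(=C)CC=CC1(C)C
F5 | step 1 | (1R)-2,2-dimethyl-6-methylidenecyclohex-3-ene-1-carboxylic acid | OC(=O)[C@@H]1C(=C)CC=CC1(C)C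
F6 | step 7 | (1S,3S,5S)-5-[(tert-butyldimethylsilyl)oxy]-3-[(chloromethanesulfonyl)oxy]-N-methoxy-N,2,2-trimethyl-6-methylidenecyclohexane-1-carboxamide | CON(C)C(=O)[C@@H]1C(=C)[C@@H](O[Si](C)(C)C(C)(C)C)C[C@H](OS(=O)(=O)CCl)C1(C)C
F7 | step 17 | (3S)-5-[(1R,3R,5S)-3-bromo-2,2-dimethyl-6-methylidene-5-(trimethylsilyloxy)cyclohexyl]-3-methyl-3-(trimethylsilyloxy)pent-1-ene | C=C[C@@](C)(O[Si](C)(C)C)CC[C@@H]1C(=C)[C@@H](O[Si](C)(C)C)C[C@@H](Br)C1(C)C
F8 | step 17 | (1S,3R,5R)-5-bromo-4,4-dimethyl-2-methylidene-3-[(3S)-3-methyl-3-(trimethylsilyloxy)pent-4-en-1-yl]cyclohexan-1-ol | C=C[C@@](C)(O[Si](C)(C)C)CC[C@@H]1C(=C)[C@@H](O)C[C@@H](Br)C1(C)C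
F9 | step 17 | C3 methanesulfonate of F8 | C=C[C@@](C)(O[Si](C)(C)C)CC[C@@H]1C(=C)[C@@H](OS(C)(=O)=O)C[C@@H](Br)C1(C)C
F10 | step 17 | C9-O-trimethylsilyl ether of the target | C=C[C@@](C)(O[Si](C)(C)C)CC[C@@H]1C(=C)[C@H](Br)C[C@@H](Br)C1(C)C
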